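**Retrosynthetic overview**

1. Cryptomerin A (21) comes from its di-O-benzyl ether 20 by hydrogenolysis; the benzyl groups sit only on the 5- and 7-oxygens of the apigenin half.
2. The strategy rests on ring A of the 4'-methoxyflavone half (C4a, C5, C6, C7, C8, C8a), a phloroglucinol ring with the aryloxy group on C6 between the C5 and C7 hydroxyls. C5–C6–C7 are taken from an aryloxymalonyl unit, C8 from the methyl carbon of a 2-methyl-4-pyranone, and C8a/C4a from C2/C3 of that pyranone.
3. 20 is traced to the tert-butyl aryloxy keto ester 17, whose acylketene closes ring A by forming the C4a–C5 bond. 17 comes from phenol 16 and diazo keto ester 9, so the C6–O bond is made at an sp3 carbon.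
4. 9 goes back through keto ester 8, pyranonylacetic acid 6 and pyranone 4 to acetylacetone and methyl 4-methoxybenzoate. 16 goes back through chalcone 14 to 2,4,6-trihydroxyacetophenone and 4-hydroxybenzaldehyde.
5. Ring order: pyranone ring C of the anisyl half (step 2), ring C of the apigenin half (step 9), ring A of the anisyl half (step 11).

Key step: step 11

Remark on the chemistry: the β-keto ester chain is assembled before the aryloxy group is attached, because an aryloxymalonate (α-C–H pKa about 13) would protonate a lithiated methylpyranone instead of acylating it. With pyranone locants O1, C2 (side chain), C3, C4 (C=O), C5, C6 (anisyl), the ring-closing carbon is C3. Compound 17 is racemic at C2 and partly enolised; this centre is destroyed in step 11.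

**Route**

Step 1
Reactants: 1 acetylacetone; 2 methyl 4-methoxybenzoate
Product: 3 1-(4-methoxyphenyl)hexane-1,3,5-trione
Conditions: 1 (2 equiv), NaH (5 equiv), DME, reflux; then aq. HCl, 0 °C
Reagents that add atoms: none
Why: Claisen-type aroylation of a β-diketone at its terminal methyl group, in which excess NaH gives the dianion of 1 in equilibrium and its less stabilised terminal carbanion attacks the non-enolisable ester 2, the triketone being removed as its sodium salt.

Step 2
Reactants: 3 1-(4-methoxyphenyl)hexane-1,3,5-trione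
Product: 4 2-(4-methoxyphenyl)-6-methyl-4H-pyran-4-one
Conditions: conc. H2SO4, 0 °C, 15 min; ice water
Reagents that add atoms: none
Why: Acid-catalysed cyclodehydration of a 1,3,5-triketone (enol oxygen of one terminal carbonyl adds to the other, then loss of water) should give the 2,6-disubstituted 4-pyranone as the only possible ring.

Step 3
Reactants: 4 2-(4-methoxyphenyl)-6-methyl-4H-pyran-4-one
Product: 6 2-[6-(4-methoxyphenyl)-4-oxo-4H-pyran-2-yl]acetic acid, via lithium dienolate 5 (not isolated)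
Conditions: LiN(SiMe3)2 (1.1 equiv), THF, −78 °C; CO2 (g), −78 to −20 °C; cold 1 M HCl
Reagents that add atoms: carbon dioxide, O=C=O; LiN(SiMe3)2, [Li+].C[Si](C)(C)[N-][Si](C)(C)C (its lithium is carried by intermediate 5 only)
Why: Vinylogous enolate formation at the only sp3 C–H of 4 (the 6-methyl group) followed by carboxylation of the lithium dienolate at its exocyclic carbon; the acid is liberated cold and used at once because it is a vinylogous β-keto acid.

Step 4
Reactants: 6 2-[6-(4-methoxyphenyl)-4-oxo-4H-pyran-2-yl]acetic acid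
Product: 8 tert-butyl 4-[6-(4-methoxyphenyl)-4-oxo-4H-pyran-2-yl]-3-oxobutanoate, via acyl imidazolide 7 (not isolated)
Conditions: CDI (1.1 equiv), THF, 0 °C to rt; then Mg(O2CCH2CO2t-Bu)2 (1.0 equiv), THF, rt to 40 °C; cold 0.5 M HCl
Reagents that add atoms: magnesium bis(mono-tert-butyl malonate), [Mg+2].CC(C)(C)OC(=O)CC([O-])=O.CC(C)(C)OC(=O)CC([O-])=O; 1,1'-carbonyldiimidazole, O=C(n1ccnc1)n1ccnc1 (its imidazole is carried by intermediate 7 only)
Why: Masamune–Brooks chain extension, in which the neutral magnesium chelate of the malonate half-ester is C-acylated by the acyl imidazolide and loses CO2, so the β-keto ester forms without a strongly basic carbanion that the acidic CH2 groups could quench.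

Step 5
Reactants: 8 tert-butyl 4-[6-(4-methoxyphenyl)-4-oxo-4H-pyran-2-yl]-3-oxobutanoate
Product: 9 tert-butyl 2-diazo-4-[6-(4-methoxyphenyl)-4-oxo-4H-pyran-2-yl]-3-oxobutanoate
Conditions: p-ABSA (1.05 equiv), Et3N (1.2 equiv), MeCN, 0 °C to rt
Reagents that add atoms: 4-acetamidobenzenesulfonyl azide (p-ABSA), CC(=O)Nc1ccc(cc1)S(=O)(=O)N=[N+]=[N-]
Why: Regitz diazo transfer with a weak amine base should occur at C2, the 1,3-dicarbonyl methylene, which is estimated to be several pKa units more acidic than the C4 methylene that is activated only vinylogously by the pyranone.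

Step 6
Reactants: 10 2,4,6-trihydroxyacetophenone
Product: 11 1-[2,4-bis(benzyloxy)-6-hydroxyphenyl]ethanone
Conditions: BnBr (2.1 equiv), K2CO3 (2.2 equiv), DMF, rt to 50 °C
Reagents that add atoms: benzyl bromide, BrCc1ccccc1
Why: Williamson etherification, in which the last ortho hydroxyl is hydrogen-bonded to the acetyl carbonyl and is the least nucleophilic, so two equivalents of benzyl bromide should stop at the 2-hydroxy-4,6-dibenzyl ether.

Step 7
Reactants: 12 4-hydroxybenzaldehyde
Product: 13 4-(methoxymethoxy)benzaldehyde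
Conditions: MOMCl (1.2 equiv), K2CO3 (2 equiv), acetone, 0 °C to rt
Reagents that add atoms: chloromethyl methyl ether, COCCl
Why: O-alkylation of the phenoxide with the reactive α-chloro ether gives a base-stable acetal, which keeps the aldehyde electrophilic under the alkaline conditions of step 8.

Step 8
Reactants: 11 1-[2,4-bis(benzyloxy)-6-hydroxyphenyl]ethanone; 13 4-(methoxymethoxy)benzaldehyde
Product: 14 (E)-1-[2,4-bis(benzyloxy)-6-hydroxyphenyl]-3-[4-(methoxymethoxy)phenyl]prop-2-en-1-one
Conditions: KOH (50% aq.), EtOH–THF, rt, 48 h; neutralise cold to pH 6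
Reagents that add atoms: none
Why: Claisen–Schmidt condensation of the methyl ketone with a non-enolisable aldehyde, in which E1cB dehydration gives the conjugated (E)-enone and any flavanone formed by oxa-Michael closure converges in step 9.

Step 9
Reactants: 14 (E)-1-[2,4-bis(benzyloxy)-6-hydroxyphenyl]-3-[4-(methoxymethoxy)phenyl]prop-2-en-1-one
Product: 16 5,7-bis(benzyloxy)-2-(4-hydroxyphenyl)-4H-chromen-4-one, via MOM-protected flavone 15 (not isolated)
Conditions: I2 (0.1 equiv), DMSO, 120 °C; then 3 M HCl, MeOH–THF, 55 °C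
Reagents that add atoms: none
Why: I2/DMSO oxidative cyclisation of a 2'-hydroxychalcone (oxa-Michael closure, α-iodination, loss of HI, DMSO re-oxidising HI) forms the flavone ring C, and acid methanolysis then removes the MOM acetal whether or not HI has already cleaved part of it, the benzyl ethers being stable to both.

Step 10
Reactants: 9 tert-butyl 2-diazo-4-[6-(4-methoxyphenyl)-4-oxo-4H-pyran-2-yl]-3-oxobutanoate; 16 5,7-bis(benzyloxy)-2-(4-hydroxyphenyl)-4H-chromen-4-one
Product: 17 tert-butyl 2-{4-[5,7-bis(benzyloxy)-4-oxo-4H-chromen-2-yl]phenoxy}-4-[6-(4-methoxyphenyl)-4-oxo-4H-pyran-2-yl]-3-oxobutanoate (racemic)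
Conditions: Rh2(OAc)4 (2 mol %), 16 (1.3 equiv), ClCH2CH2Cl, 60 °C, slow addition of 9
Reagents that add atoms: none
Why: Rhodium-carbenoid O–H insertion (oxonium ylide, then 1,2-proton shift) of an α-diazo-β-keto ester into a phenol joins the ether oxygen to the sp3 carbon C2; the new stereocentre forms racemic, is enolisable and disappears in step 11.

Step 11
Reactants: 17 tert-butyl 2-{4-[5,7-bis(benzyloxy)-4-oxo-4H-chromen-2-yl]phenoxy}-4-[6-(4-methoxyphenyl)-4-oxo-4H-pyran-2-yl]-3-oxobutanoate (racemic)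
Product: 20 6-{4-[5,7-bis(benzyloxy)-4-oxo-4H-chromen-2-yl]phenoxy}-5,7-dihydroxy-2-(4-methoxyphenyl)-4H-chromen-4-one, via aryloxy acylketene 18 (not isolated), via 4aH-dienone tautomer 19 (not isolated)
Conditions: xylene (0.005 M), 135 °C, slow addition of 17, N2 sweep to carry off t-BuOH
Reagents that add atoms: none
Why: Proposed new method: the enol form of 17 loses tert-butanol through a six-membered transition state, as tert-butyl acetoacetates do above 100 °C, to give the α-aryloxy acylketene 18; enolisation of its ketone towards the pyranone CH2 then gives a (Z)-dienylketene whose termini are the ketene carbon and C3 of the pyranone. Thermal disrotatory 6π electrocyclisation (equally, intramolecular C-acylation of the enol-ether-like C3 by the ketene carbon) forms the C4a–C5 bond and closes ring A as the six-membered dienone 19, which tautomerises to the 5,7-dihydroxy-6-aryloxy benzene ring. The closest known reactions are the acylketene chemistry of tert-butyl β-keto esters and dioxinones, the 6π closure of dienylketenes to phenols in the Danheiser benzannulation, and the Claisen-type aromatisation of polyketo esters to acylphloroglucinols; closure onto a 4-pyranone carbon has no direct precedent. No stereocentre remains, since C2 of 17 becomes sp2 and the C4a–H centre of 19 is lost on aromatisation. The step needs chemoselectivity for intramolecular C–C closure over ketene dimerisation, O-acylation of product phenols and re-capture by tert-butanol, which slow addition at high dilution and removal of tert-butanol should secure. The regiochemistry (aryloxy on C6, not C8) is fixed by the substrate, because O1 is already in place in the pyranone and C3 is the only ring carbon within six-membered reach of the ketene carbon.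

Step 12
Reactants: 20 6-{4-[5,7-bis(benzyloxy)-4-oxo-4H-chromen-2-yl]phenoxy}-5,7-dihydroxy-2-(4-methoxyphenyl)-4H-chromen-4-one
Product: 21 cryptomerin A
Conditions: H2 (1 atm), 10% Pd/C, THF–MeOH (1:1), rt
Reagents that add atoms: none
Why: Catalytic hydrogenolysis of the two benzyl aryl ethers; the flavone C2=C3 bonds, the diaryl ether and the methyl ether should not be reduced at 1 atm and room temperature.

**Compound list**

1 | acetylacetone | CC(=O)CC(C)=O | starting material
2 | methyl 4-methoxybenzoate | COC(=O)c1ccc(OC)cc1 | starting material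
3 | 1-(4-methoxyphenyl)hexane-1,3,5-trione | COc1ccc(cc1)C(=O)CC(=O)CC(C)=O | intermediate
4 | 2-(4-methoxyphenyl)-6-methyl-4H-pyran-4-one | COc1ccc(cc1)-c1cc(=O)cc(C)o1 | intermediate
5 | lithium 6-(4-methoxyphenyl)-2-methylidene-2H-pyran-4-olate (lithium dienolate of 4) | [Li+].[O-]C1=CC(=C)OC(=C1)c1ccc(OC)cc1 | intermediate
6 | 2-[6-(4-methoxyphenyl)-4-oxo-4H-pyran-2-yl]acetic acid | COc1ccc(cc1)-c1cc(=O)cc(CC(=O)O)o1 | intermediate
7 | 2-[2-(1H-imidazol-1-yl)-2-oxoethyl]-6-(4-methoxyphenyl)-4H-pyran-4-one (acyl imidazolide of 6) | COc1ccc(cc1)-c1cc(=O)cc(CC(=O)n2ccnc2)o1 | intermediate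
8 | tert-butyl 4-[6-(4-methoxyphenyl)-4-oxo-4H-pyran-2-yl]-3-oxobutanoate | COc1ccc(cc1)-c1cc(=O)cc(CC(=O)CC(=O)OC(C)(C)C)o1 | intermediate
9 | tert-butyl 2-diazo-4-[6-(4-methoxyphenyl)-4-oxo-4H-pyran-2-yl]-3-oxobutanoate | COc1ccc(cc1)-c1cc(=O)cc(CC(=O)C(=[N+]=[N-])C(=O)OC(C)(C)C)o1 | intermediate
10 | 2,4,6-trihydroxyacetophenone | CC(=O)c1c(O)cc(O)cc1O | starting material
11 | 1-[2,4-bis(benzyloxy)-6-hydroxyphenyl]ethanone | CC(=O)c1c(O)cc(OCc2ccccc2)cc1OCc1ccccc1 | intermediate
12 | 4-hydroxybenzaldehyde | O=Cc1ccc(O)cc1 | starting material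
13 | 4-(methoxymethoxy)benzaldehyde | COCOc1ccc(C=O)cc1 | intermediate
14 | (E)-1-[2,4-bis(benzyloxy)-6-hydroxyphenyl]-3-[4-(methoxymethoxy)phenyl]prop-2-en-1-one | COCOc1ccc(/C=C/C(=O)c2c(O)cc(OCc3ccccc3)cc2OCc2ccccc2)cc1 | intermediate
15 | 5,7-bis(benzyloxy)-2-[4-(methoxymethoxy)phenyl]-4H-chromen-4-one | COCOc1ccc(cc1)-c1cc(=O)c2c(OCc3ccccc3)cc(OCc3ccccc3)cc2o1 | intermediate
16 | 5,7-bis(benzyloxy)-2-(4-hydroxyphenyl)-4H-chromen-4-one | Oc1ccc(cc1)-c1cc(=O)c2c(OCc3ccccc3)cc(OCc3ccccc3)cc2o1 | intermediate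
17 | tert-butyl 2-{4-[5,7-bis(benzyloxy)-4-oxo-4H-chromen-2-yl]phenoxy}-4-[6-(4-methoxyphenyl)-4-oxo-4H-pyran-2-yl]-3-oxobutanoate (racemic) | CC(C)(C)OC(=O)C(Oc1ccc(cc1)-c1cc(=O)c2c(OCc3ccccc3)cc(OCc3ccccc3)cc2o1)C(=O)Cc1cc(=O)cc(o1)-c1ccc(OC)cc1 | intermediate
18 | 2-{4-[5,7-bis(benzyloxy)-4-oxo-4H-chromen-2-yl]phenoxy}-4-[6-(4-methoxyphenyl)-4-oxo-4H-pyran-2-yl]but-1-ene-1,3-dione (aryloxy acylketene) | O=C=C(Oc1ccc(cc1)-c1cc(=O)c2c(OCc3ccccc3)cc(OCc3ccccc3)cc2o1)C(=O)Cc1cc(=O)cc(o1)-c1ccc(OC)cc1 | intermediate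
19 | 6-{4-[5,7-bis(benzyloxy)-4-oxo-4H-chromen-2-yl]phenoxy}-7-hydroxy-2-(4-methoxyphenyl)-4aH-chromene-4,5-dione (racemic, transient) | COc1ccc(cc1)C1=CC(=O)C2C(=O)C(Oc3ccc(cc3)-c3cc(=O)c4c(OCc5ccccc5)cc(OCc5ccccc5)cc4o3)=C(O)C=C2O1 | intermediate
20 | 6-{4-[5,7-bis(benzyloxy)-4-oxo-4H-chromen-2-yl]phenoxy}-5,7-dihydroxy-2-(4-methoxyphenyl)-4H-chromen-4-one | COc1ccc(cc1)-c1cc(=O)c2c(O)c(Oc3ccc(cc3)-c3cc(=O)c4c(OCc5ccccc5)cc(OCc5ccccc5)cc4o3)c(O)cc2o1 | intermediate
21 | cryptomerin A, 6-[4-(5,7-dihydroxy-4-oxo-4H-chromen-2-yl)phenoxy]-5,7-dihydroxy-2-(4-methoxyphenyl)-4H-chromen-4-one | COc1ccc(-c2cc(=O)c3c(O)c(Oc4ccc(-c5cc(=O)c6c(O)cc(O)cc6o5)cc4)c(O)cc3o2)cc1 | target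

**Step count**

Total steps: 12. Longest linear sequence: 8 steps (steps 1, 2, 3, 4, 5, 10, 11, 12); the apigenin branch (steps 6 to 9) joins at step 10.

**Steps most likely to fail**

Step 11. The acylketene may be consumed by intermolecular paths (dimerisation, acylation of product phenols, re-capture by tert-butanol followed by slow hydrolysis and decarboxylation) faster than the weakly nucleophilic pyranone C3 closes onto it. Heating keto ester 8 alone, which should give acacetin by the same closure, would be a cheap rehearsal.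

The fallback uses the classical diaryl-ether disconnection; it sets out from 11 and 16 and comes back at 21. Claisen–Schmidt condensation of 11 with 4-methoxybenzaldehyde (KOH, EtOH) should give (E)-1-[2,4-bis(benzyloxy)-6-hydroxyphenyl]-3-(4-methoxyphenyl)prop-2-en-1-one F1. I2/DMSO cyclisation should give 5,7-bis(benzyloxy)-2-(4-methoxyphenyl)-4H-chromen-4-one F2. BCl3 in CH2Cl2 at −78 °C should remove only the chelated 5-O-benzyl group to give 7-(benzyloxy)-5-hydroxy-2-(4-methoxyphenyl)-4H-chromen-4-one F3. Iodination ortho to the free 5-hydroxyl with benzyltrimethylammonium dichloroiodate and CaCO3 in CH2Cl2–MeOH should give 7-(benzyloxy)-5-hydroxy-6-iodo-2-(4-methoxyphenyl)-4H-chromen-4-one F4. Re-benzylation (BnBr, K2CO3, DMF) should give 5,7-bis(benzyloxy)-6-iodo-2-(4-methoxyphenyl)-4H-chromen-4-one F5. Ullmann-type coupling of F5 with 16 (CuI, picolinic acid, K3PO4, DMSO, 90 °C) should give 5,7-bis(benzyloxy)-6-{4-[5,7-bis(benzyloxy)-4-oxo-4H-chromen-2-yl]phenoxy}-2-(4-methoxyphenyl)-4H-chromen-4-one F6. Hydrogenolysis under the conditions of step 12 then gives 21.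

Step 10. The rhodium carbenoid may be diverted into intramolecular attack on the pyranone (C3 or the ring and carbonyl oxygens) or into carbene dimerisation before the weakly nucleophilic, poorly soluble phenol intercepts it.

The fallback forms the same C–O bond by substitution; it sets out from 8 and comes back at 17. Chlorination of 8 at C2 (SO2Cl2, CH2Cl2, 0 °C) should give tert-butyl 2-chloro-4-[6-(4-methoxyphenyl)-4-oxo-4H-pyran-2-yl]-3-oxobutanoate F7. Displacement of chloride by the phenoxide of 16 (K2CO3, acetone, rt) should then give 17.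

Step 5. Diazo transfer may lose regioselectivity (transfer to the C4 methylene or double transfer) if the vinylogous activation by the pyranone is stronger than estimated.

The fallback brings the aryloxy group in with the malonyl unit; it sets out from 16 (with imidazolide 7 made from 6 as in step 4) and comes back at 17, bypassing 8 and 9. Commercial tert-butyl ethyl malonate is chlorinated (SO2Cl2) to tert-butyl ethyl 2-chloromalonate F8. Phenol 16 is alkylated with F8 (K2CO3, acetone) to give tert-butyl ethyl 2-{4-[5,7-bis(benzyloxy)-4-oxo-4H-chromen-2-yl]phenoxy}malonate F9. The ethyl ester is saponified selectively (KOH, 1 equiv, EtOH–THF, 0 °C) to 3-tert-butoxy-2-{4-[5,7-bis(benzyloxy)-4-oxo-4H-chromen-2-yl]phenoxy}-3-oxopropanoic acid F10. The magnesium salt of F10 (MgCl2, Et3N, THF) is acylated by imidazolide 7 and loses CO2 (Masamune–Brooks conditions) to give 17. The nucleophile here is a neutral magnesium chelate, so proton transfer does not defeat the acylation.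

**Further compounds**

F1 | step 11 | (E)-1-[2,4-bis(benzyloxy)-6-hydroxyphenyl]-3-(4-methoxyphenyl)prop-2-en-1-one | COc1ccc(/C=C/C(=O)c2c(O)cc(OCc3ccccc3)cc2OCc2ccccc2)cc1
F2 | step 11 | 5,7-bis(benzyloxy)-2-(4-methoxyphenyl)-4H-chromen-4-one | COc1ccc(cc1)-c1cc(=O)c2c(OCc3ccccc3)cc(OCc3ccccc3)cc2o1
F3 | step 11 | 7-(benzyloxy)-5-hydroxy-2-(4-methoxyphenyl)-4H-chromen-4-one | COc1ccc(cc1)-c1cc(=O)c2c(O)cc(OCc3ccccc3)cc2o1
F4 | step 11 | 7-(benzyloxy)-5-hydroxy-6-iodo-2-(4-methoxyphenyl)-4H-chromen-4-one | COc1ccc(cc1)-c1cc(=O)c2c(O)c(I)c(OCc3ccccc3)cc2o1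
F5 | step 11 | 5,7-bis(benzyloxy)-6-iodo-2-(4-methoxyphenyl)-4H-chromen-4-one | COc1ccc(cc1)-c1cc(=O)c2c(OCc3ccccc3)c(I)c(OCc3ccccc3)cc2o1
F6 | step 11 | 5,7-bis(benzyloxy)-6-{4-[5,7-bis(benzyloxy)-4-oxo-4H-chromen-2-yl]phenoxy}-2-(4-methoxyphenyl)-4H-chromen-4-one | COc1ccc(cc1)-c1cc(=O)c2c(OCc3ccccc3)c(Oc3ccc(cc3)-c3cc(=O)c4c(OCc5ccccc5)cc(OCc5ccccc5)cc4o3)c(OCc3ccccc3)cc2o1
F7 | step 10 | tert-butyl 2-chloro-4-[6-(4-methoxyphenyl)-4-oxo-4H-pyran-2-yl]-3-oxobutanoate | COc1ccc(cc1)-c1cc(=O)cc(CC(=O)C(Cl)C(=O)OC(C)(C)C)o1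
F8 | step 5 | tert-butyl ethyl 2-chloromalonate | CCOC(=O)C(Cl)C(=O)OC(C)(C)C
F9 | step 5 | tert-butyl ethyl 2-{4-[5,7-bis(benzyloxy)-4-oxo-4H-chromen-2-yl]phenoxy}malonate | CCOC(=O)C(Oc1ccc(cc1)-c1cc(=O)c2c(OCc3ccccc3)cc(OCc3ccccc3)cc2o1)C(=O)OC(C)(C)C
F10 | step 5 | 3-tert-butoxy-2-{4-[5,7-bis(benzyloxy)-4-oxo-4H-chromen-2-yl]phenoxy}-3-oxopropanoic acid | OC(=O)C(Oc1ccc(cc1)-c1cc(=O)c2c(OCc3ccccc3)cc(OCc3ccccc3)cc2o1)C(=O)OC(C)(C)C
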